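## Retrosynthetic overview

1. Both stereocentres are bought. C2 comes in (2S)-liquiritigenin 1, which already holds rings A, B and C, so no ring is formed in the route. The side-chain carbinol comes in methyl (4R)-2,2-dimethyl-1,3-dioxolane-4-carboxylate 2 (from D-mannitol).
2. Key disconnection: the aryl–CH2 bond between ring B and the 2-hydroxy-3-methylbut-3-enyl chain. It is made last, by a blue-light nickel/photoredox coupling of a ring B aryl iodide with a C5 hydroxy tosylate; the 7-acetate is removed in the same flask.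
3. The prenyl group is put on by Stille coupling on a 3',5'-diiodide, made by phenol-directed iodination once ring A is masked as its 7-acetate.
4. The C5 unit: ester 2 → tertiary alcohol → isopropenyl dioxolane → diol → primary tosylate; the C–O bond of the stereocentre is never broken.

Assumption: commercial liquiritigenin is the natural (2S)-enantiomer in high ee (to be checked by chiral HPLC on receipt).

## Route

Step 1
Reactants: 1 (2S)-7-hydroxy-2-(4-hydroxyphenyl)-2,3-dihydro-4H-chromen-4-one
Product: 3 (2S)-2-(4-hydroxyphenyl)-4-oxo-3,4-dihydro-2H-chromen-7-yl acetate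
Conditions: AcCl (1.0 equiv), i-Pr2NEt (1.05 equiv), THF, −78 → −20 °C
Reagents that add atoms: acetyl chloride, CC(=O)Cl
Why: Regioselective O-acylation: the 7-hydroxyl (para to the ketone, pKa about 7.5) is ionised far more than the 4'-hydroxyl and is trapped kinetically by the very reactive acid chloride at low temperature, and the ester then deactivates ring A for step 2.

Step 2
Reactants: 3 (2S)-2-(4-hydroxyphenyl)-4-oxo-3,4-dihydro-2H-chromen-7-yl acetate
Product: 5 (2S)-2-(4-hydroxy-3,5-diiodophenyl)-4-oxo-3,4-dihydro-2H-chromen-7-yl acetate, via monoiodide 4 (not isolated)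
Conditions: N-iodosuccinimide (2.2 equiv), TFA (20 mol %), MeCN, 0 → 25 °C, dark
Reagents that add atoms: N-iodosuccinimide, O=C1CCC(=O)N1I
Why: Electrophilic aromatic iodination: the free phenol of ring B directs iodine to both ortho positions (para is blocked), while ring A is switched off by the acetate and the ketone, and C2 is not touched.

Step 3
Reactants: 5 (2S)-2-(4-hydroxy-3,5-diiodophenyl)-4-oxo-3,4-dihydro-2H-chromen-7-yl acetate; 6 tributyl(3-methylbut-2-en-1-yl)stannane (1.0 equiv)
Product: 7 (2S)-2-[4-hydroxy-3-iodo-5-(3-methylbut-2-en-1-yl)phenyl]-4-oxo-3,4-dihydro-2H-chromen-7-yl acetate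
Conditions: Pd(PPh3)4 (5 mol %), DMF, 80 °C
Reagents that add atoms: none
Why: Stille coupling under neutral, base-free conditions spares the acetate and the C2 centre; one equivalent of stannane on the symmetric diiodide gives the mono-prenyl product statistically (expected about 45%, 5 recovered and recycled), with the linear prenyl isomer favoured.

Step 4
Reactants: 2 methyl (4R)-2,2-dimethyl-1,3-dioxolane-4-carboxylate
Product: 9 2-[(4R)-2,2-dimethyl-1,3-dioxolan-4-yl]propan-2-ol, via methyl ketone 8 (not isolated)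
Conditions: MeMgBr (3 equiv), THF, 0 → 25 °C; aq. NH4Cl
Reagents that add atoms: methylmagnesium bromide, C[Mg]Br
Why: Double Grignard addition to the ester through the ketone is faster than enolisation, so the α-alkoxy stereocentre keeps its configuration.

Step 5
Reactants: 9 2-[(4R)-2,2-dimethyl-1,3-dioxolan-4-yl]propan-2-ol
Product: 10 (4S)-2,2-dimethyl-4-(prop-1-en-2-yl)-1,3-dioxolane
Conditions: SOCl2 (1.3 equiv), pyridine, CH2Cl2, −20 → 0 °C
Reagents that add atoms: none
Why: E2 dehydration of the tertiary chlorosulfite takes one of six methyl hydrogens in preference to the single ring hydrogen next to oxygen, giving the isopropenyl group; the stereocentre is a spectator (its descriptor changes to S only through the CIP priorities).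

Step 6
Reactants: 10 (4S)-2,2-dimethyl-4-(prop-1-en-2-yl)-1,3-dioxolane
Product: 11 (2S)-3-methylbut-3-ene-1,2-diol
Conditions: Dowex 50WX8 (H+ form), MeOH/H2O 9:1, 25 °C
Reagents that add atoms: none
Why: Acid-catalysed acetal hydrolysis cleaves at the acetal carbon, so the allylic C–O bond and its configuration are retained.

Step 7
Reactants: 11 (2S)-3-methylbut-3-ene-1,2-diol
Product: 12 (2S)-2-hydroxy-3-methylbut-3-en-1-yl 4-methylbenzenesulfonate
Conditions: TsCl (1.05 equiv), Bu2SnO (2 mol %), Et3N (1.1 equiv), CH2Cl2, 0 → 25 °C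
Reagents that add atoms: 4-toluenesulfonyl chloride, Cc1ccc(cc1)S(=O)(=O)Cl
Why: Tin-acetal-catalysed sulfonylation of a terminal 1,2-diol is selective for the primary hydroxyl and leaves the secondary carbinol untouched.

Step 8
Reactants: 7 (2S)-2-[4-hydroxy-3-iodo-5-(3-methylbut-2-en-1-yl)phenyl]-4-oxo-3,4-dihydro-2H-chromen-7-yl acetate; 12 (2S)-2-hydroxy-3-methylbut-3-en-1-yl 4-methylbenzenesulfonate (1.5 equiv)
Product: 15 (2S)-7-hydroxy-2-{4-hydroxy-3-[(2R)-2-hydroxy-3-methylbut-3-en-1-yl]-5-(3-methylbut-2-en-1-yl)phenyl}-2,3-dihydro-4H-chromen-4-one, via iodohydrin 13 (not isolated), via coupled acetate 14 (not isolated)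
Conditions: 12, NaI (2 equiv), DMA, 50 °C, 3 h; then 7, NiBr2·dme (10 mol %), 4,4'-di-tert-butyl-2,2'-bipyridine (12 mol %), 4CzIPN (2 mol %), Et3N (4 equiv), blue LEDs (450 nm), 25 °C, 24 h; then MeOH, 25 °C, 2 h
Reagents that add atoms: none
Why: Proposed new method: an iodide-relayed nickel/organophotoredox cross-electrophile coupling of an unprotected ortho-iodophenol with a free β-hydroxy homoallylic sulfonate, not yet shown for a 2-hydroxyalk-3-enyl electrophile or on a base-labile flavanone. Mechanistic reasoning: iodide turns tosylate 12 into iodohydrin 13; photoexcited 4CzIPN oxidises Et3N to an α-aminoalkyl radical that abstracts the iodine atom and gives the primary β-hydroxyalkyl radical; the reduced photocatalyst returns the catalyst to zerovalent nickel, which inserts into the C–I bond of 7; the aryl–nickel species captures the radical and reductive elimination from trivalent nickel forms the aryl–CH2 bond. The bought carbinol centre lies one carbon from the radical and keeps its C–O bond, so it is retained (it is named R in the product only because the CIP priorities change). The 3-exo closure that would start a 1,2-vinyl shift should be slow at the methyl-bearing alkene carbon compared with capture at 10 mol % nickel. The phenol should stay un-ionised with Et3N in DMA, so C2 does not epimerise. Et3N/MeOH then removes the activated 7-acetate. Closest known reaction type: nickel/photoredox coupling of aryl iodides with terminal aliphatic epoxides through in-situ iodohydrins, and halogen-atom-transfer cross-electrophile couplings.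

## Compound list

1 | (2S)-7-hydroxy-2-(4-hydroxyphenyl)-2,3-dihydro-4H-chromen-4-one, (S)-liquiritigenin | Oc1ccc([C@@H]2CC(=O)c3ccc(O)cc3O2)cc1 | starting material
2 | methyl (4R)-2,2-dimethyl-1,3-dioxolane-4-carboxylate | COC(=O)[C@H]1COC(C)(C)O1 | starting material
3 | (2S)-2-(4-hydroxyphenyl)-4-oxo-3,4-dihydro-2H-chromen-7-yl acetate | Oc1ccc([C@@H]2CC(=O)c3ccc(OC(C)=O)cc3O2)cc1 | intermediate
4 | (2S)-2-(4-hydroxy-3-iodophenyl)-4-oxo-3,4-dihydro-2H-chromen-7-yl acetate | Oc1ccc([C@@H]2CC(=O)c3ccc(OC(C)=O)cc3O2)cc1I | intermediate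
5 | (2S)-2-(4-hydroxy-3,5-diiodophenyl)-4-oxo-3,4-dihydro-2H-chromen-7-yl acetate | Oc1c(I)cc([C@@H]2CC(=O)c3ccc(OC(C)=O)cc3O2)cc1I | intermediate
6 | tributyl(3-methylbut-2-en-1-yl)stannane | CCCC[Sn](CCCC)(CCCC)CC=C(C)C | starting material
7 | (2S)-2-[4-hydroxy-3-iodo-5-(3-methylbut-2-en-1-yl)phenyl]-4-oxo-3,4-dihydro-2H-chromen-7-yl acetate | CC(C)=CCc1cc([C@@H]2CC(=O)c3ccc(OC(C)=O)cc3O2)cc(I)c1O | intermediate
8 | 1-[(4R)-2,2-dimethyl-1,3-dioxolan-4-yl]ethan-1-one | CC(=O)[C@H]1COC(C)(C)O1 | intermediate
9 | 2-[(4R)-2,2-dimethyl-1,3-dioxolan-4-yl]propan-2-ol | CC(C)(O)[C@H]1COC(C)(C)O1 | intermediate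
10 | (4S)-2,2-dimethyl-4-(prop-1-en-2-yl)-1,3-dioxolane | C=C(C)[C@H]1COC(C)(C)O1 | intermediate
11 | (2S)-3-methylbut-3-ene-1,2-diol | C=C(C)[C@H](O)CO | intermediate
12 | (2S)-2-hydroxy-3-methylbut-3-en-1-yl 4-methylbenzenesulfonate | C=C(C)[C@H](O)COS(=O)(=O)c1ccc(C)cc1 | intermediate
13 | (2S)-1-iodo-3-methylbut-3-en-2-ol | C=C(C)[C@H](O)CI | intermediate
14 | (2S)-2-{4-hydroxy-3-[(2R)-2-hydroxy-3-methylbut-3-en-1-yl]-5-(3-methylbut-2-en-1-yl)phenyl}-4-oxo-3,4-dihydro-2H-chromen-7-yl acetate | C=C(C)[C@H](O)Cc1cc([C@@H]2CC(=O)c3ccc(OC(C)=O)cc3O2)cc(CC=C(C)C)c1O | intermediate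
15 | (2S)-7-hydroxy-2-{4-hydroxy-3-[(2R)-2-hydroxy-3-methylbut-3-en-1-yl]-5-(3-methylbut-2-en-1-yl)phenyl}-2,3-dihydro-4H-chromen-4-one | C=C(C)[C@H](O)Cc1cc([C@@H]2CC(=O)c3ccc(O)cc3O2)cc(CC=C(C)C)c1O | target

## Step count and risks

Total steps: 8. Longest linear sequence: 5 (2 → 9 → 10 → 11 → 12 → 15, steps 4 to 8); the branch from 1 is 4 steps (1, 2, 3, 8).

Step 8 (the proposed coupling) is the most likely to fail. Possible failures are loss of iodine from 7 without coupling, a 1,2-vinyl shift of the homoallyl radical, O-alkylation of the phenol, or a sluggish tosylate-to-iodide exchange. The fallback uses known chemistry and sets out from 12 and 7. Tosylate 12 is converted with NaI in acetone at 50 °C into iodohydrin 13, now isolated. Silylation (TBSCl, imidazole, DMF) gives tert-butyl{[(2S)-1-iodo-3-methylbut-3-en-2-yl]oxy}dimethylsilane F1. F1 is joined to 7 by the established light-free, manganese-driven nickel reductive coupling of aryl iodides with primary alkyl iodides (NiI2, 4,4'-di-tert-butyl-2,2'-bipyridine, pyridine, Mn powder, DMPU, 60 °C). This gives (2S)-2-{3-[(2R)-2-[(tert-butyldimethylsilyl)oxy]-3-methylbut-3-en-1-yl]-4-hydroxy-5-(3-methylbut-2-en-1-yl)phenyl}-4-oxo-3,4-dihydro-2H-chromen-7-yl acetate F2. HF·pyridine in THF at 0 °C removes the silyl group and the route is rejoined at 14, which is deacetylated with Et3N/MeOH as in step 8. This fallback does not remove the vinyl-shift risk, since the same radical is formed.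

Step 3 (mono-Stille on a symmetric diiodide) is limited to about half conversion to 7. It may also lose stannane to the acidic diiodophenol or give some branched prenyl isomer. The fallback replaces cross-coupling by O-alkylation and a [3,3] shift, and sets out from 4, obtained by stopping step 2 at 1.0 equiv of N-iodosuccinimide. Monoiodide 4 is O-alkylated with 2-methylbut-3-yn-2-yl trifluoroacetate (CuCl2·2H2O cat., DBU, MeCN, 0 °C, short contact to protect C2) to (2S)-2-{3-iodo-4-[(2-methylbut-3-yn-2-yl)oxy]phenyl}-4-oxo-3,4-dihydro-2H-chromen-7-yl acetate F3. Semihydrogenation (H2, Pd on CaCO3 poisoned with Pb(OAc)2, quinoline, EtOAc) gives (2S)-2-{3-iodo-4-[(2-methylbut-3-en-2-yl)oxy]phenyl}-4-oxo-3,4-dihydro-2H-chromen-7-yl acetate F4. Heating F4 in toluene at 110 °C brings about the aromatic Claisen rearrangement, which can only go to the free ortho position, and the route is rejoined at 7 with no statistical loss.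

Step 5 (dehydration) may give some of the isomeric enol ether or tertiary chloride, and 10 is volatile. The fallback builds the alkene by olefination and sets out from 2. Ester 2 with Me(MeO)NH·HCl and i-PrMgCl in THF at −20 °C gives (4R)-N-methoxy-N,2,2-trimethyl-1,3-dioxolane-4-carboxamide F5. MeMgBr converts F5 into ketone 8, now isolated. Wittig methylenation (Ph3PCH3Br, KN(SiMe3)2, THF, −78 → 0 °C) rejoins the route at 10.

## Further compounds

F1 | step 8 | tert-butyl{[(2S)-1-iodo-3-methylbut-3-en-2-yl]oxy}dimethylsilane | C=C(C)[C@H](O[Si](C)(C)C(C)(C)C)CI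
F2 | step 8 | (2S)-2-{3-[(2R)-2-[(tert-butyldimethylsilyl)oxy]-3-methylbut-3-en-1-yl]-4-hydroxy-5-(3-methylbut-2-en-1-yl)phenyl}-4-oxo-3,4-dihydro-2H-chromen-7-yl acetate | C=C(C)[C@H](O[Si](C)(C)C(C)(C)C)Cc1cc([C@@H]2CC(=O)c3ccc(OC(C)=O)cc3O2)cc(CC=C(C)C)c1O
F3 | step 3 | (2S)-2-{3-iodo-4-[(2-methylbut-3-yn-2-yl)oxy]phenyl}-4-oxo-3,4-dihydro-2H-chromen-7-yl acetate | C#CC(C)(C)Oc1ccc([C@@H]2CC(=O)c3ccc(OC(C)=O)cc3O2)cc1I
F4 | step 3 | (2S)-2-{3-iodo-4-[(2-methylbut-3-en-2-yl)oxy]phenyl}-4-oxo-3,4-dihydro-2H-chromen-7-yl acetate | C=CC(C)(C)Oc1ccc([C@@H]2CC(=O)c3ccc(OC(C)=O)cc3O2)cc1I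
F5 | step 5 | (4R)-N-methoxy-N,2,2-trimethyl-1,3-dioxolane-4-carboxamide | CON(C)C(=O)[C@H]1COC(C)(C)O1
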